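**Retrosynthetic overview**

1. Numbering: upper unit C1–C15 (lactone C12–O–C8, exo-methylene C13, methyl C14 on C10, acetyl C4/C15); lower unit primed (spiro carbon C11', bridging C13'H2). In the given SMILES the two halves are antipodal (upper 7R,8R,10S; lower 7'S,8'S,10'R), so they are made separately.
2. Acetyl C3–C4: Negishi coupling on a ring C enol triflate. Ring C (C11'–C13', then C1–C2): Michael/aldol annulation of an upper bis-methylene keto lactone with a lower α-acetyl lactone.
3. Lower side chain C1'–C2': B-alkyl Suzuki coupling of an enol triflate. Methyls C14/C14': Stille coupling on α-iodo enones.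
4. Both cis-lactones (C7–C11 bond, C7 centre): rhodium-carbenoid C–H insertion of diazoacetates, run in both antipodal series.
5. Both series come from the meso endoperoxide of cyclohepta-1,3-diene by enantiodivergent Kornblum–DeLaMare rearrangement. Ring order: seven-membered rings (bought), then lactones, then ring C.

Assumption: the quinidine-derived catalyst of step 2 is taken to give (S)-3 and Rh2(4R-MPPIM)4 to be the matched catalyst for 8 (MPPIM = methyl 2-oxo-1-(3-phenylpropanoyl)imidazolidine-4-carboxylate, a bridging carboxamidate); if a sense is the reverse, the enantiomeric catalysts are exchanged between the two series.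

**Route**

Step 1
Reactants: 1 cyclohepta-1,3-diene
Product: 2 6,7-dioxabicyclo[3.2.2]non-8-ene (meso cis-endoperoxide)
Conditions: O2, hν, tetraphenylporphyrin (cat.), CH2Cl2, 0 °C
Reagents that add atoms: dioxygen O=O
Why: Singlet-oxygen [4+2] cycloaddition (photooxygenation) to the cyclic diene is suprafacial and can only give the cis, meso endoperoxide.

Step 2
Reactants: 2 6,7-dioxabicyclo[3.2.2]non-8-ene
Product: 3 (S)-4-hydroxycyclohept-2-en-1-one
Conditions: 9-O-acetylcupreidine (5 mol %), CH2Cl2, 23 °C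
Reagents that add atoms: none
Why: Enantioselective Kornblum–DeLaMare rearrangement: the chiral amine removes one of the two enantiotopic bridgehead protons and O–O cleavage gives the γ-hydroxy enone, so the carbinol centre (later C8) is set by the catalyst.

Step 3
Reactants: 3 (S)-4-hydroxycyclohept-2-en-1-one
Product: 4 (S)-4-hydroxy-2-iodocyclohept-2-en-1-one
Conditions: I2, pyridine, CH2Cl2, 0 → 23 °C
Reagents that add atoms: iodine II
Why: α-Iodination of the enone by conjugate addition of pyridine, iodination of the enolate and E1cB loss of pyridine (addition–elimination of Baylis–Hillman type), which leaves the carbinol centre alone.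

Step 4
Reactants: 4 (S)-4-hydroxy-2-iodocyclohept-2-en-1-one
Product: 5 (S)-4-hydroxy-2-methylcyclohept-2-en-1-one
Conditions: Me4Sn, PdCl2(PhCN)2 (5 mol %), AsPh3, CuI (10 mol %), NMP, 80 °C
Reagents that add atoms: tetramethylstannane C[Sn](C)(C)C
Why: Stille cross-coupling: zerovalent palladium inserts into the activated C–I bond of the α-iodo enone and copper-assisted methyl transfer places the future C14 methyl regiospecifically on C10.

Step 5
Reactants: 5 (S)-4-hydroxy-2-methylcyclohept-2-en-1-one
Product: 6 (2S,4S)-4-hydroxy-2-methylcycloheptan-1-one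
Conditions: H2 (1 atm), 5 % Pd/C, EtOAc, 23 °C
Reagents that add atoms: none
Why: Heterogeneous catalytic hydrogenation of the enone C=C; weakly haptophilic palladium delivers hydrogen anti to the allylic hydroxyl so the methyl ends cis to OH, and this cis-2,4 isomer is also expected to be the thermodynamic one at the epimerisable α-carbon.

Step 6
Reactants: 6 (2S,4S)-4-hydroxy-2-methylcycloheptan-1-one
Product: 7 (1S,3S)-3-methyl-4-oxocycloheptyl 2-bromoacetate
Conditions: BrCH2COBr, NaHCO3, MeCN, 0 °C
Reagents that add atoms: bromoacetyl bromide BrCC(Br)=O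
Why: O-Acylation of the secondary alcohol by the acid bromide under weakly basic conditions brings in C11 and C12 without epimerising the α-methyl ketone.

Step 7
Reactants: 7 (1S,3S)-3-methyl-4-oxocycloheptyl 2-bromoacetate
Product: 8 (1S,3S)-3-methyl-4-oxocycloheptyl 2-diazoacetate
Conditions: TsNHNHTs, DBU, THF, 0 °C
Reagents that add atoms: N,N'-bis(4-methylbenzenesulfonyl)hydrazine Cc1ccc(cc1)S(=O)(=O)NNS(=O)(=O)c1ccc(C)cc1
Why: N-Alkylation of the bis-sulfonylhydrazine by the bromoacetate and base-induced loss of two sulfinate ions (Bamford–Stevens-type elimination) give the diazoacetate under conditions the ketone tolerates.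

Step 8
Reactants: 8 (1S,3S)-3-methyl-4-oxocycloheptyl 2-diazoacetate
Product: 9 (3aR,7S,8aR)-7-methylhexahydro-2H-cyclohepta[b]furan-2,6(3H)-dione
Conditions: Rh2(4R-MPPIM)4 (1 mol %), CH2Cl2, 40 °C, slow addition
Reagents that add atoms: none
Why: Proposed new method: site- and diastereoselective intramolecular carbenoid C–H insertion on an unsymmetrical keto diazoacetate, in which the electrophilic divalent-rhodium carbenoid inserts through a five-membered transition state with retention into the C7–H bond cis to the ester oxygen (cis-fused γ-lactone, C7 set) and spares the other flanking methylene C9 because its C–H bonds are β to the ring carbonyl (inductively deactivated) and adjacent to the methyl-bearing carbon, the matched chiral carboxamidate reinforcing this choice; closest known reaction type: enantioselective γ-lactone formation from unsubstituted cycloalkyl diazoacetates with chiral dirhodium carboxamidates.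

Step 9
Reactants: 9 (3aR,7S,8aR)-7-methylhexahydro-2H-cyclohepta[b]furan-2,6(3H)-dione
Product: 11 (3aR,7S,8aR)-3,5-bis[(dimethylamino)methyl]-7-methylhexahydro-2H-cyclohepta[b]furan-2,6(3H)-dione (epimers at C3 and C5), via dilithium bis-enolate 10 (not isolated)
Conditions: LiN(i-Pr)2 (2.3 equiv), THF, −78 °C; then CH2=NMe2+ I− (2.6 equiv), −78 → 23 °C
Reagents that add atoms: N,N-dimethylmethyleneiminium iodide (Eschenmoser's salt) C=[N+](C)C.[I-]
Why: Double Mannich reaction: kinetic deprotonation takes the unsubstituted ketone α-CH2 (C5, not the methyl-bearing C10) and then the lactone α-CH2, both enolates are aminomethylated, and the two new centres are erased in step 21.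

Step 10
Reactants: 11 the bis-Mannich base
Product: 12 (3aR,7S,8aR)-7-methyl-3,5-bis[(trimethylammonio)methyl]hexahydro-2H-cyclohepta[b]furan-2,6(3H)-dione diiodide (epimers at C3 and C5)
Conditions: MeI (excess), MeCN, 23 °C
Reagents that add atoms: iodomethane CI
Why: Exhaustive N-methylation (Menshutkin quaternisation) turns both amines into trimethylammonium leaving groups for later E1cB release of the two exocyclic methylenes.

Step 11
Reactants: 2 6,7-dioxabicyclo[3.2.2]non-8-ene
Product: 13 (R)-4-hydroxycyclohept-2-en-1-one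
Conditions: 9-O-acetylcupreine (5 mol %), CH2Cl2, 23 °C
Reagents that add atoms: none
Why: The same enantioselective Kornblum–DeLaMare rearrangement with the pseudo-enantiomeric base removes the other bridgehead proton and gives the antipodal carbinol centre (later C8').

Step 12
Reactants: 13 (R)-4-hydroxycyclohept-2-en-1-one
Product: 14 (R)-4-hydroxy-2-iodocyclohept-2-en-1-one
Conditions: I2, pyridine, CH2Cl2, 0 → 23 °C
Reagents that add atoms: iodine II
Why: α-Iodination by pyridine addition–elimination as in step 3, in the antipodal series.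

Step 13
Reactants: 14 (R)-4-hydroxy-2-iodocyclohept-2-en-1-one
Product: 15 (R)-4-hydroxy-2-methylcyclohept-2-en-1-one
Conditions: Me4Sn, PdCl2(PhCN)2 (5 mol %), AsPh3, CuI (10 mol %), NMP, 80 °C
Reagents that add atoms: tetramethylstannane C[Sn](C)(C)C
Why: Stille cross-coupling as in step 4 installs the C14' methyl on C10'.

Step 14
Reactants: 15 (R)-4-hydroxy-2-methylcyclohept-2-en-1-one
Product: 16 (2R,4R)-4-hydroxy-2-methylcycloheptan-1-one
Conditions: H2 (1 atm), 5 % Pd/C, EtOAc, 23 °C
Reagents that add atoms: none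
Why: Heterogeneous hydrogenation anti to the hydroxyl as in step 5 gives the cis-2,4 isomer, which is also expected to be the thermodynamic one.

Step 15
Reactants: 16 (2R,4R)-4-hydroxy-2-methylcycloheptan-1-one
Product: 17 (1R,3R)-3-methyl-4-oxocycloheptyl 2-bromoacetate
Conditions: BrCH2COBr, NaHCO3, MeCN, 0 °C
Reagents that add atoms: bromoacetyl bromide BrCC(Br)=O
Why: O-Acylation as in step 6 brings in C11' and C12'.

Step 16
Reactants: 17 (1R,3R)-3-methyl-4-oxocycloheptyl 2-bromoacetate
Product: 18 (1R,3R)-3-methyl-4-oxocycloheptyl 2-diazoacetate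
Conditions: TsNHNHTs, DBU, THF, 0 °C
Reagents that add atoms: N,N'-bis(4-methylbenzenesulfonyl)hydrazine Cc1ccc(cc1)S(=O)(=O)NNS(=O)(=O)c1ccc(C)cc1
Why: Hydrazine alkylation and double sulfinate elimination (Bamford–Stevens type) as in step 7.

Step 17
Reactants: 18 (1R,3R)-3-methyl-4-oxocycloheptyl 2-diazoacetate
Product: 19 (3aS,7R,8aS)-7-methylhexahydro-2H-cyclohepta[b]furan-2,6(3H)-dione
Conditions: Rh2(4S-MPPIM)4 (1 mol %), CH2Cl2, 40 °C, slow addition
Reagents that add atoms: none
Why: Proposed new method: the same site- and diastereoselective carbenoid C–H insertion as in step 8 with the enantiomeric catalyst, the divalent-rhodium carbenoid inserting with retention into the C7'–H bond cis to the ester oxygen while the carbonyl-deactivated and more hindered C9' methylene is spared; closest known reaction type: enantioselective γ-lactone formation from unsubstituted cycloalkyl diazoacetates with chiral dirhodium carboxamidates.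

Step 18
Reactants: 19 (3aS,7R,8aS)-7-methylhexahydro-2H-cyclohepta[b]furan-2,6(3H)-dione
Product: 21 (3aS,7R,8aS)-7-methyl-2-oxo-3,3a,4,7,8,8a-hexahydro-2H-cyclohepta[b]furan-6-yl trifluoromethanesulfonate, via potassium ketone enolate 20 (not isolated)
Conditions: KN(SiMe3)2 (1.05 equiv), THF, −78 °C; then PhNTf2, −78 → 0 °C
Reagents that add atoms: N-phenylbis(trifluoromethanesulfonimide) O=S(=O)(N(c1ccccc1)S(=O)(=O)C(F)(F)F)C(F)(F)F
Why: Kinetic deprotonation takes the unsubstituted ketone α-CH2 (the lactone α-protons are several pK units less acidic) and O-triflation gives the C1'=C5' enol triflate with the C10' methyl centre untouched.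

Step 19
Reactants: 21 the enol triflate; 22 2-methyl-2-vinyl-1,3-dioxolane
Product: 24 (3aS,7R,8aS)-7-methyl-6-[2-(2-methyl-1,3-dioxolan-2-yl)ethyl]-3,3a,4,7,8,8a-hexahydro-2H-cyclohepta[b]furan-2-one, via B-alkyl-9-borabicyclo[3.3.1]nonane 23 (not isolated)
Conditions: 22, 9-BBN-H, THF, 0 → 23 °C; then 21, PdCl2(dppf) (5 mol %), AsPh3, Cs2CO3, DMF/H2O, 23 °C
Reagents that add atoms: none
Why: Anti-Markovnikov hydroboration followed by B-alkyl Suzuki–Miyaura coupling, in which zerovalent palladium inserts into the enol triflate and base-activated alkyl transfer from boron forms the C1'–C2' bond with the ring olefin fixed at C1'=C5'.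

Step 20
Reactants: 24 the coupled lactone
Product: 26 (3aS,7R,8aS)-3-acetyl-7-methyl-6-[2-(2-methyl-1,3-dioxolan-2-yl)ethyl]-3,3a,4,7,8,8a-hexahydro-2H-cyclohepta[b]furan-2-one (C3 epimers and enol), via lithium lactone enolate 25 (not isolated)
Conditions: LiN(SiMe3)2 (2.2 equiv), THF, −78 °C; then 1-acetylimidazole, −78 → 0 °C
Reagents that add atoms: 1-acetylimidazole CC(=O)n1ccnc1
Why: Crossed Claisen condensation (C-acylation of the lactone enolate, the second equivalent of base holding the product as its enolate) supplies C2 and C3 and makes C11' a soft Michael donor whose configuration is fixed only in step 21.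

Step 21
Reactants: 12 the bis-ammonium diiodide; 26 the α-acetyl lactone
Product: 29 ring C ketol (target skeleton with C1–OH; C2H2; C3=O; C4' ketone as 1,3-dioxolane; all nine stereocentres as in the target), via bis-methylene keto lactone 27 (not isolated), via Michael adduct 28 (not isolated)
Conditions: 12, NaHCO3, H2O/CH2Cl2, 0 °C; dried organic phase + 26, KN(SiMe3)2 (0.3 equiv), THF, −40 → 0 °C
Reagents that add atoms: none
Why: E1cB loss of both ammonium groups frees the exo-methylene ketone and the α-methylene lactone, the enolate of 26 adds (Michael) to the far more electrophilic enone through its convex face anti to C6' so that C13' ends cis to H7' at the spiro carbon, and after base-relayed equilibration of C5 the methyl-ketone enolate closes onto C1 (intramolecular aldol of a Robinson-type annulation halted at the ketol) from the face opposite the C10 methyl and the upper lactone, giving cis-fused ring C with C1–OH cis to the C10 methyl.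

Step 22
Reactants: 29 the ring C ketol
Product: 30 C1 triethylsilyl ether of ketol 29
Conditions: Et3SiOTf, 2,6-lutidine, CH2Cl2, −78 → −20 °C
Reagents that add atoms: triethylsilyl trifluoromethanesulfonate CC[Si](CC)(CC)OS(=O)(=O)C(F)(F)F
Why: Silylation of the hindered tertiary alcohol with the silyl triflate blocks retro-aldol cleavage in the next step, while the ketal and both lactones survive the buffered low-temperature conditions.

Step 23
Reactants: 30 the silyl ether
Product: 32 C2=C3 enol triflate of 30 (C3–OSO2CF3), via potassium C2 enolate 31 (not isolated)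
Conditions: KN(SiMe3)2, THF, −78 °C; then PhNTf2, −78 → −20 °C
Reagents that add atoms: N-phenylbis(trifluoromethanesulfonimide) O=S(=O)(N(c1ccccc1)S(=O)(=O)C(F)(F)F)C(F)(F)F
Why: Enolisation is regiospecific because C2 is the only α-carbon bearing hydrogen (C11' is quaternary), and O-triflation at −78 °C outruns β-elimination of the silyloxy group.

Step 24
Reactants: 32 the enol triflate; 33 ethyl vinyl ether
Product: 36 C3-(1-ethoxyvinyl) diene (32 with OTf replaced by C(OEt)=CH2), via 1-ethoxyvinyllithium 34 (not isolated), via chloro(1-ethoxyvinyl)zinc 35 (not isolated)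
Conditions: 33, t-BuLi, THF, −78 → 0 °C; ZnCl2, 0 °C; then 32, Pd(PPh3)4 (10 mol %), 50 °C
Reagents that add atoms: none
Why: Negishi cross-coupling: α-lithiation of the vinyl ether, transmetalation to zinc, oxidative addition of zerovalent palladium into the hindered enol triflate and reductive elimination form the C3–C4 bond as a masked acetyl group, the organozinc being inert to both lactones.

Step 25
Reactants: 36 the ethoxy diene
Product: 37 target CNP0195550.4
Conditions: 1 M HCl, THF/H2O, 23 °C
Reagents that add atoms: water O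
Why: Acid hydrolysis of the enol ether (to the C4 ketone, completing the γ-hydroxy enone), of the dioxolane and of the silyl ether in one operation touches no stereocentre, the tertiary allylic alcohol being deactivated toward ionisation by the conjugated acetyl group.

**Compound list**

1 | cyclohepta-1,3-diene | C1=CC=CCCC1 | starting material
2 | 6,7-dioxabicyclo[3.2.2]non-8-ene (meso cis-endoperoxide) | C1C[C@@H]2C=C[C@H](C1)OO2 | intermediate
3 | (S)-4-hydroxycyclohept-2-en-1-one | O[C@@H]1C=CC(=O)CCC1 | intermediate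
4 | (S)-4-hydroxy-2-iodocyclohept-2-en-1-one | O[C@@H]1C=C(I)C(=O)CCC1 | intermediate
5 | (S)-4-hydroxy-2-methylcyclohept-2-en-1-one | O[C@@H]1C=C(C)C(=O)CCC1 | intermediate
6 | (2S,4S)-4-hydroxy-2-methylcycloheptan-1-one | O[C@@H]1C[C@H](C)C(=O)CCC1 | intermediate
7 | (1S,3S)-3-methyl-4-oxocycloheptyl 2-bromoacetate | BrCC(=O)O[C@@H]1C[C@H](C)C(=O)CCC1 | intermediate
8 | (1S,3S)-3-methyl-4-oxocycloheptyl 2-diazoacetate | [N-]=[N+]=CC(=O)O[C@@H]1C[C@H](C)C(=O)CCC1 | intermediate
9 | (3aR,7S,8aR)-7-methylhexahydro-2H-cyclohepta[b]furan-2,6(3H)-dione (cis-fused keto lactone, upper series) | C1C(=O)O[C@@H]2C[C@H](C)C(=O)CC[C@H]12 | intermediate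
10 | dilithium bis-enolate of 9 (ketone enolate toward C5 and lactone enolate) | [Li+].[Li+].C1=C([O-])O[C@@H]2C[C@H](C)C([O-])=CC[C@H]12 | intermediate
11 | (3aR,7S,8aR)-3,5-bis[(dimethylamino)methyl]-7-methylhexahydro-2H-cyclohepta[b]furan-2,6(3H)-dione (epimers at C3 and C5) | CN(C)CC1C(=O)O[C@@H]2C[C@H](C)C(=O)C(CN(C)C)C[C@H]12 | intermediate
12 | (3aR,7S,8aR)-7-methyl-3,5-bis[(trimethylammonio)methyl]hexahydro-2H-cyclohepta[b]furan-2,6(3H)-dione diiodide (epimers at C3 and C5) | C[N+](C)(C)CC1C(=O)O[C@@H]2C[C@H](C)C(=O)C(C[N+](C)(C)C)C[C@H]12.[I-].[I-] | intermediate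
13 | (R)-4-hydroxycyclohept-2-en-1-one | O[C@H]1C=CC(=O)CCC1 | intermediate
14 | (R)-4-hydroxy-2-iodocyclohept-2-en-1-one | O[C@H]1C=C(I)C(=O)CCC1 | intermediate
15 | (R)-4-hydroxy-2-methylcyclohept-2-en-1-one | O[C@H]1C=C(C)C(=O)CCC1 | intermediate
16 | (2R,4R)-4-hydroxy-2-methylcycloheptan-1-one | O[C@H]1C[C@@H](C)C(=O)CCC1 | intermediate
17 | (1R,3R)-3-methyl-4-oxocycloheptyl 2-bromoacetate | BrCC(=O)O[C@H]1C[C@@H](C)C(=O)CCC1 | intermediate
18 | (1R,3R)-3-methyl-4-oxocycloheptyl 2-diazoacetate | [N-]=[N+]=CC(=O)O[C@H]1C[C@@H](C)C(=O)CCC1 | intermediate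
19 | (3aS,7R,8aS)-7-methylhexahydro-2H-cyclohepta[b]furan-2,6(3H)-dione (cis-fused keto lactone, lower series) | C1C(=O)O[C@H]2C[C@@H](C)C(=O)CC[C@@H]12 | intermediate
20 | potassium ketone enolate of 19 (toward C5) | [K+].C1C(=O)O[C@H]2C[C@@H](C)C([O-])=CC[C@@H]12 | intermediate
21 | (3aS,7R,8aS)-7-methyl-2-oxo-3,3a,4,7,8,8a-hexahydro-2H-cyclohepta[b]furan-6-yl trifluoromethanesulfonate | C1C(=O)O[C@H]2C[C@@H](C)C(OS(=O)(=O)C(F)(F)F)=CC[C@@H]12 | intermediate
22 | 2-methyl-2-vinyl-1,3-dioxolane | C=CC1(C)OCCO1 | starting material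
23 | 9-[2-(2-methyl-1,3-dioxolan-2-yl)ethyl]-9-borabicyclo[3.3.1]nonane | CC1(CCB2[C@@H]3CCC[C@H]2CCC3)OCCO1 | intermediate
24 | (3aS,7R,8aS)-7-methyl-6-[2-(2-methyl-1,3-dioxolan-2-yl)ethyl]-3,3a,4,7,8,8a-hexahydro-2H-cyclohepta[b]furan-2-one | C1C(=O)O[C@H]2C[C@@H](C)C(CCC3(C)OCCO3)=CC[C@@H]12 | intermediate
25 | lithium lactone enolate of 24 | [Li+].C1=C([O-])O[C@H]2C[C@@H](C)C(CCC3(C)OCCO3)=CC[C@@H]12 | intermediate
26 | (3aS,7R,8aS)-3-acetyl-7-methyl-6-[2-(2-methyl-1,3-dioxolan-2-yl)ethyl]-3,3a,4,7,8,8a-hexahydro-2H-cyclohepta[b]furan-2-one (C3 epimers and enol) | CC(=O)C1C(=O)O[C@H]2C[C@@H](C)C(CCC3(C)OCCO3)=CC[C@@H]12 | intermediate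
27 | (3aR,7S,8aR)-7-methyl-3,5-dimethylidenehexahydro-2H-cyclohepta[b]furan-2,6(3H)-dione | C=C1C(=O)O[C@@H]2C[C@H](C)C(=O)C(=C)C[C@H]12 | intermediate
28 | Michael adduct: 1,5-diketone in which C13'H2 links C5 of the upper unit (both C5 epimers) to the quaternary C11' of the lower α-acetyl lactone (C13' cis to H7', acetyl cis to C6') | C=C1C(=O)O[C@@H]2C[C@H](C)C(=O)C(C[C@]3(C(C)=O)C(=O)O[C@H]4C[C@@H](C)C(CCC5(C)OCCO5)=CC[C@@H]34)C[C@H]12 | intermediate
29 | ring C ketol: target skeleton with C1–OH, C2H2 and C3 ketone in place of the acetyl enone, C4' ketone as 1,3-dioxolane, stereocentres as in the target | C=C1C(=O)O[C@@H]2C[C@H](C)[C@@]3(O)CC(=O)[C@@]4(C[C@H]3C[C@H]12)C(=O)O[C@H]1C[C@@H](C)C(CCC5(C)OCCO5)=CC[C@H]14 | intermediate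
30 | C1 triethylsilyl ether of 29 | C=C1C(=O)O[C@@H]2C[C@H](C)[C@@]3(O[Si](CC)(CC)CC)CC(=O)[C@@]4(C[C@H]3C[C@H]12)C(=O)O[C@H]1C[C@@H](C)C(CCC5(C)OCCO5)=CC[C@H]14 | intermediate
31 | potassium C2=C3 enolate of 30 | [K+].C=C1C(=O)O[C@@H]2C[C@H](C)[C@@]3(O[Si](CC)(CC)CC)C=C([O-])[C@@]4(C[C@H]3C[C@H]12)C(=O)O[C@H]1C[C@@H](C)C(CCC5(C)OCCO5)=CC[C@H]14 | intermediate
32 | C2=C3 enol triflate of 30 (triflate on C3) | C=C1C(=O)O[C@@H]2C[C@H](C)[C@@]3(O[Si](CC)(CC)CC)C=C(OS(=O)(=O)C(F)(F)F)[C@@]4(C[C@H]3C[C@H]12)C(=O)O[C@H]1C[C@@H](C)C(CCC5(C)OCCO5)=CC[C@H]14 | intermediate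
33 | ethyl vinyl ether | C=COCC | starting material
34 | 1-ethoxyvinyllithium | [Li]C(=C)OCC | intermediate
35 | chloro(1-ethoxyvinyl)zinc | Cl[Zn]C(=C)OCC | intermediate
36 | C3-(1-ethoxyvinyl) diene: 32 with the triflate replaced by C(OEt)=CH2 | C=C1C(=O)O[C@@H]2C[C@H](C)[C@@]3(O[Si](CC)(CC)CC)C=C(C(=C)OCC)[C@@]4(C[C@H]3C[C@H]12)C(=O)O[C@H]1C[C@@H](C)C(CCC5(C)OCCO5)=CC[C@H]14 | intermediate
37 | CNP0195550.4 | C=C1C(=O)O[C@@H]2C[C@H](C)[C@@]3(O)C=C(C(C)=O)[C@@]4(C[C@H]3C[C@H]12)C(=O)O[C@H]1C[C@@H](C)C(CCC(C)=O)=CC[C@H]14 | target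

**Step count and risks**

Total step count: 25. Longest linear sequence: 16 steps (step 1, steps 11–20, steps 21–25).

Step 8, the proposed new C–H insertion (step 17 is its mirror image). It may insert at C9, give the trans-fused lactone, or lose the carbene to dimerisation. The fallback uses known chemistry and builds the lactone by enolate alkylation and ketone reduction, with the roles of the two oxygenated carbons of 3 exchanged (its ketone becomes C8, its carbinol the later C1 ketone). It sets out from 3 and comes back at 9.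
- t-BuMe2SiCl/imidazole gives (S)-4-[(tert-butyldimethylsilyl)oxy]cyclohept-2-en-1-one F1.
- LiN(i-Pr)2 then ethyl bromoacetate alkylate the α'-carbon to the (1R,5S) silyloxy keto ester F2; this α-centre is epimerisable and is equilibrated and separated.
- Me2CuLi/Me3SiCl adds the methyl anti to the silyloxy group to give the (1R,4S,5S) methyl keto ester F3.
- LiBH(s-Bu)3 reduces the ketone from the face opposite the acetate arm to the cis hydroxy ester F4, which TsOH closes to the silyloxy lactone F5.
- Bu4NF gives the hydroxy lactone F6, and Dess–Martin periodinane oxidises it to 9.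
- For step 17 the same sequence sets out from 13 and comes back at 19, through the antipodal silyl enone F7, alkylated enone F8, methyl keto ester F9, hydroxy ester F10, silyloxy lactone F11 and hydroxy lactone F12.

Step 21, the Michael/aldol annulation. The C5 equilibration may not funnel into the desired cis-fused ketol, or the quaternary β-keto lactone may cleave under base. The fallback abandons the base-relayed domino for a stepwise, aminocatalytic closure. It sets out from 12 and 26: the Michael addition is run with Et3N alone and the diketone 28 is isolated. Ring C is then closed by a Hajos–Parrish-type enamine aldol (proline, matched enantiomer, DMF, 23 °C), which stops at the ketol and comes back at 29. No compound outside the list arises (F0).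

Step 23, enol triflate formation. The enolate may eliminate the β-silyloxy group. The fallback avoids the enolate altogether and sets out from 30: 1-ethoxyvinyllithium 34 adds to the C3 ketone at −78 °C to give the tertiary C3 carbinol F13. Burgess reagent then dehydrates it toward C2, the only carbon with β-hydrogens, and the route is rejoined at 36.

Further compounds
F1 | step 8 | (S)-4-[(tert-butyldimethylsilyl)oxy]cyclohept-2-en-1-one | CC(C)(C)[Si](C)(C)O[C@@H]1C=CC(=O)CCC1
F2 | step 8 | ethyl 2-[(1R,5S)-5-[(tert-butyldimethylsilyl)oxy]-2-oxocyclohept-3-en-1-yl]acetate | CCOC(=O)C[C@@H]1C(=O)C=C[C@@H](O[Si](C)(C)C(C)(C)C)CC1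
F3 | step 8 | ethyl 2-[(1R,4S,5S)-5-[(tert-butyldimethylsilyl)oxy]-4-methyl-2-oxocycloheptyl]acetate | CCOC(=O)C[C@@H]1C(=O)C[C@H](C)[C@@H](O[Si](C)(C)C(C)(C)C)CC1
F4 | step 8 | ethyl 2-[(1R,2R,4S,5S)-5-[(tert-butyldimethylsilyl)oxy]-2-hydroxy-4-methylcycloheptyl]acetate | CCOC(=O)C[C@@H]1[C@H](O)C[C@H](C)[C@@H](O[Si](C)(C)C(C)(C)C)CC1
F5 | step 8 | (3aR,6S,7S,8aR)-6-[(tert-butyldimethylsilyl)oxy]-7-methyloctahydro-2H-cyclohepta[b]furan-2-one | C1C(=O)O[C@@H]2C[C@H](C)[C@@H](O[Si](C)(C)C(C)(C)C)CC[C@H]12
F6 | step 8 | (3aR,6S,7S,8aR)-6-hydroxy-7-methyloctahydro-2H-cyclohepta[b]furan-2-one | C1C(=O)O[C@@H]2C[C@H](C)[C@@H](O)CC[C@H]12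
F7 | step 17 | (R)-4-[(tert-butyldimethylsilyl)oxy]cyclohept-2-en-1-one | CC(C)(C)[Si](C)(C)O[C@H]1C=CC(=O)CCC1
F8 | step 17 | ethyl 2-[(1S,5R)-5-[(tert-butyldimethylsilyl)oxy]-2-oxocyclohept-3-en-1-yl]acetate | CCOC(=O)C[C@H]1C(=O)C=C[C@H](O[Si](C)(C)C(C)(C)C)CC1
F9 | step 17 | ethyl 2-[(1S,4R,5R)-5-[(tert-butyldimethylsilyl)oxy]-4-methyl-2-oxocycloheptyl]acetate | CCOC(=O)C[C@H]1C(=O)C[C@@H](C)[C@H](O[Si](C)(C)C(C)(C)C)CC1
F10 | step 17 | ethyl 2-[(1S,2S,4R,5R)-5-[(tert-butyldimethylsilyl)oxy]-2-hydroxy-4-methylcycloheptyl]acetate | CCOC(=O)C[C@H]1[C@@H](O)C[C@@H](C)[C@H](O[Si](C)(C)C(C)(C)C)CC1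
F11 | step 17 | (3aS,6R,7R,8aS)-6-[(tert-butyldimethylsilyl)oxy]-7-methyloctahydro-2H-cyclohepta[b]furan-2-one | C1C(=O)O[C@H]2C[C@@H](C)[C@H](O[Si](C)(C)C(C)(C)C)CC[C@@H]12
F12 | step 17 | (3aS,6R,7R,8aS)-6-hydroxy-7-methyloctahydro-2H-cyclohepta[b]furan-2-one | C1C(=O)O[C@H]2C[C@@H](C)[C@H](O)CC[C@@H]12
F0 | step 21 | none | none
F13 | step 23 | C3 carbinol: 30 with C3 bearing OH and 1-ethoxyvinyl in place of the ketone (C3 epimers) | C=C1C(=O)O[C@@H]2C[C@H](C)[C@@]3(O[Si](CC)(CC)CC)CC(O)(C(=C)OCC)[C@@]4(C[C@H]3C[C@H]12)C(=O)O[C@H]1C[C@@H](C)C(CCC5(C)OCCO5)=CC[C@H]14
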